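**A direct plan and its weak points**

A direct plan would join an A-ring 2-hydroxyaryl homoprenyl ketone A1 and a B-ring 3-prenylaroyl chloride A2 by Baker–Venkataraman acyl transfer to the 1,3-diketone A3, and would close the pyranone by heating A3 in aqueous acid, which would also remove the acetals.
Three steps would weaken it:
- The run-up to A1 (C–H borylation, oxidation, formylation, Grignard addition, re-oxidation) would spend five steps on an acylphloroglucinol pattern that commercial trihydroxyphenyl carbonyl compounds already hold.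
- The acyl transfer to A3 would ask a branched enolate carbon to attack a hindered ortho-alkoxyaryl ester under excess amide base, on both finished fragments.
- The acid cyclodehydration of A3 would leave the ring closure to chance: once the B-ring acetals fall, either ortho-hydroxyaryl ketone could close on the other carbonyl, and the hot acid would meet two prenyl groups beside free phenols.

**Plan of the new route**

- Cuts: C3–C4 and O1–C2 of ring C are cut together, leaving salicylaldehyde 8 and aryl prenyl alkyne 6; both prenyl CH2–C bonds of 6 are then cut back to arylacetylene 3.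
- Ring order: rings A and B are bought as hydroxybenzaldehydes; ring C arises in the step that unites the halves (union at C3–C4), not after it.
- Enabling feature: C4 is a carbonyl carbon ortho to O1 on ring A (the formyl C–H/O–H pair of a salicylaldehyde), and C2=C3 carries aryl on the O-bound carbon and alkyl on the acyl-bound carbon (the insertion polarity of an aryl alkyl alkyne).
- Second feature: C3 and C3′ are the two most acidic C–H sites of 3 (sp C–H; ring C–H between two OMOM groups), so both prenyl groups come from one dianion.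
- Weak steps avoided: the acyl carbon is bought at the aldehyde level; there is no diketone and no acyl transfer; the ring closes at the metal with a single free phenol, so the final acid only exchanges acetals, cold and dilute.

Key step: step 5

Remark: kuwanon T has no stereocentre and no stereogenic double bond, so no enantiomer has to be selected.

**Route**

Step 1
Reactants: 1 2,4-dihydroxybenzaldehyde
Product: 2 2,4-bis(methoxymethoxy)benzaldehyde
Conditions: MOMCl (3 equiv), K2CO3 (4 equiv), acetone, reflux
Reagents that add atoms: chloromethyl methyl ether, COCCl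
Why: Williamson-type O-alkylation (acetal protection) of both phenols, the hydrogen-bonded 2-OH included; the MOM ethers should resist base, organolithiums and the Rh/Cu step and later direct the ring lithiation.

Step 2
Reactants: 2 2,4-bis(methoxymethoxy)benzaldehyde
Product: 3 1-ethynyl-2,4-bis(methoxymethoxy)benzene
Conditions: dimethyl (1-diazo-2-oxopropyl)phosphonate (1.3 equiv), K2CO3 (2 equiv), MeOH, 0 °C → rt
Reagents that add atoms: dimethyl (1-diazo-2-oxopropyl)phosphonate, COP(=O)(OC)C(=[N+]=[N-])C(C)=O
Why: Seyferth–Gilbert homologation in the Ohira–Bestmann form: methoxide unmasks the diazomethylphosphonate, whose Horner–Wadsworth–Emmons addition to the non-enolisable aldehyde and loss of N2 (1,2-H shift of the alkylidene carbene) should give the terminal alkyne under conditions the acetals tolerate.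

Step 3
Reactants: 3 1-ethynyl-2,4-bis(methoxymethoxy)benzene; 4 prenyl bromide (1-bromo-3-methylbut-2-ene)
Product: 6 2,4-bis(methoxymethoxy)-3-(3-methylbut-2-en-1-yl)-1-(5-methylhex-4-en-1-yn-1-yl)benzene, via dilithio species 5 (not isolated)
Conditions: n-BuLi (2.3 equiv), THF, −78 → 0 °C; then CuI (10 mol %), 4 (2.6 equiv), −78 °C → rt
Reagents that add atoms: none
Why: Sequential deprotonation should give the C,C-dianion, first at the sp C–H and then by directed ortho-metalation at C3 (the only ring position flanked by two OMOM groups); the aryllithium is alkylated directly and the acetylide under copper catalysis, each at the primary carbon of 4 (SN2), so that the future 3′- and 3-prenyl groups are installed in one flask.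

Step 4
Reactants: 7 2,4,6-trihydroxybenzaldehyde
Product: 8 2-hydroxy-4,6-bis(methoxymethoxy)benzaldehyde
Conditions: MOMCl (2.2 equiv), i-Pr2NEt (2.5 equiv), CH2Cl2, 0 °C → rt
Reagents that add atoms: chloromethyl methyl ether, COCCl
Why: Selective Williamson-type acetalisation: the 4-OH and one ortho-OH should react, while the last ortho-OH is held in a hydrogen bond to the formyl group and stays free, which is the O–H that has to become O1.

Step 5
Reactants: 6 2,4-bis(methoxymethoxy)-3-(3-methylbut-2-en-1-yl)-1-(5-methylhex-4-en-1-yn-1-yl)benzene; 8 2-hydroxy-4,6-bis(methoxymethoxy)benzaldehyde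
Product: 9 2-[2,4-bis(methoxymethoxy)-3-(3-methylbut-2-en-1-yl)phenyl]-5,7-bis(methoxymethoxy)-3-(3-methylbut-2-en-1-yl)-4H-chromen-4-one
Conditions: [RhCl(cod)]2 (2.5 mol %), 1,2,3,4-tetraphenylcyclopenta-1,3-diene (10 mol %), Cu(OAc)2·H2O (2.1 equiv), o-xylene, 120 °C, N2
Reagents that add atoms: none
Why: Rh(III)-catalysed oxidative [4+2] annulation of a salicylaldehyde with an internal alkyne: the phenoxide of 8 binds rhodium, the formyl C–H is cleaved with acetate assistance to a five-membered acyl rhodacycle, 6 inserts into the Rh–acyl bond, and C–O reductive elimination from the seven-membered oxarhodacycle should release 9 while Cu(OAc)2 reoxidises Rh(I). The closest known reaction type is the rhodium/copper-mediated oxidative coupling of salicylaldehydes with internal alkynes to 2,3-disubstituted chromones. Ring C is the only ring closed; C3–C4 forms by insertion and O1–C2 by reductive elimination at the metal, not by attack of a phenol on a carbonyl group or an alkyne, so neither a 5-exo (aurone) mode nor an acid-dependent dehydration is available. No stereocentre is formed. The step needs regioselective insertion (aryl-bearing carbon to Rh and then to O1, CH2-bearing carbon to the acyl carbon), which the aryl/alkyl polarisation of 6 should secure as in related Rh(III) alkyne annulations and which chelation of rhodium by the 2-OMOM oxygen of ring B should support; it also needs a single closure, secured because the salicyl OH of 8 is the only free phenol in either partner. The trisubstituted prenyl alkenes are poor ligands for Rh(III) and should take no part in the cycle.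

Step 6
Reactants: 9 2-[2,4-bis(methoxymethoxy)-3-(3-methylbut-2-en-1-yl)phenyl]-5,7-bis(methoxymethoxy)-3-(3-methylbut-2-en-1-yl)-4H-chromen-4-one
Product: 10 kuwanon T
Conditions: HCl (0.5 M), MeOH/THF 4:1, 0 °C → rt; NaHCO3
Reagents that add atoms: none
Why: Acid-catalysed transacetalisation to methanol should remove the four MOM groups as dimethoxymethane; because ring C is already closed the acid has only to exchange acetals and can be dilute and cold, conditions under which trisubstituted alkenes beside phenols are not expected to be protonated.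

**Compound list**

1 | 2,4-dihydroxybenzaldehyde | O=Cc1ccc(O)cc1O | starting material
2 | 2,4-bis(methoxymethoxy)benzaldehyde | COCOc1ccc(C=O)c(OCOC)c1 | intermediate
3 | 1-ethynyl-2,4-bis(methoxymethoxy)benzene | C#Cc1ccc(OCOC)cc1OCOC | intermediate
4 | prenyl bromide (1-bromo-3-methylbut-2-ene) | CC(C)=CCBr | starting material
5 | lithium [3-lithio-2,4-bis(methoxymethoxy)phenyl]acetylide (dilithio species, not isolated) | [Li]C#Cc1ccc(OCOC)c([Li])c1OCOC | intermediate
6 | 2,4-bis(methoxymethoxy)-3-(3-methylbut-2-en-1-yl)-1-(5-methylhex-4-en-1-yn-1-yl)benzene | CC(C)=CCC#Cc1ccc(OCOC)c(CC=C(C)C)c1OCOC | intermediate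
7 | 2,4,6-trihydroxybenzaldehyde | O=Cc1c(O)cc(O)cc1O | starting material
8 | 2-hydroxy-4,6-bis(methoxymethoxy)benzaldehyde | COCOc1cc(O)c(C=O)c(OCOC)c1 | intermediate
9 | 2-[2,4-bis(methoxymethoxy)-3-(3-methylbut-2-en-1-yl)phenyl]-5,7-bis(methoxymethoxy)-3-(3-methylbut-2-en-1-yl)-4H-chromen-4-one | CC(C)=CCc1c(OCOC)ccc(-c2oc3cc(OCOC)cc(OCOC)c3c(=O)c2CC=C(C)C)c1OCOC | intermediate
10 | kuwanon T, 2-[2,4-dihydroxy-3-(3-methylbut-2-en-1-yl)phenyl]-5,7-dihydroxy-3-(3-methylbut-2-en-1-yl)-4H-chromen-4-one (achiral) | CC(C)=CCc1c(O)ccc(-c2oc3cc(O)cc(O)c3c(=O)c2CC=C(C)C)c1O | target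

**Step count**

Total steps: 6. Longest linear sequence: 5 steps (1 → 2 → 3 → 6 → 9 → 10; steps 1, 2, 3, 5, 6).

**Steps most likely to fail**

Step 5. Insertion of the ortho-substituted aryl alkyne may be slow. Decarbonylation of the acyl rhodium could then take over, as could isomerisation of the skipped enyne at its doubly activated CH2 or π-acid-induced cyclisation of the 2-(methoxymethoxy)aryl alkyne to a benzofuran. Regiocontrol of the insertion may also be lost. The fallback would make C3–C4 by acetylide addition, O1–C2 by conjugate ring closure and the C3–prenyl bond last. It would set out from 3 (through 5) and 8 and come back at 9. Dianion 5 would be alkylated with one equivalent of 4 in the absence of copper, where only the aryllithium should react, to give lithium [2,4-bis(methoxymethoxy)-3-prenylphenyl]acetylide F1. The lithium phenoxide of 8 would be added to the same flask to give the propargylic alcohol F2. MnO2 in CH2Cl2 would give the 2-hydroxyaryl ynone F3, and DMAP-catalysed 6-endo oxa-Michael closure would give the 3-unsubstituted tetra-MOM flavone F4. Deprotonation at C3 with LDA at −78 °C and addition of ZnCl2 would give the 3-zincated flavone F5 (not isolated). Its Pd(PPh3)4-catalysed Negishi-type coupling with 4 at the primary carbon would return 9.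

Step 3. Ring lithiation in the presence of the acetylide may be incomplete or misdirected (C5 instead of C3). Attack at the tertiary end of 4 (SN2′) would give a 1,1-dimethylallyl group. Remaining aryllithium may deprotonate the newly formed doubly activated CH2. The fallback would make and alkylate the two anions one after the other and form the skipped enyne without any organolithium. It would set out from 3 and come back at 6. n-BuLi and TIPSCl would give the silyl alkyne F6. Directed ortho-lithiation (n-BuLi, THF, 0 °C) and alkylation with 4 would give the ring-prenylated silyl alkyne F7. TBAF would free the terminal alkyne F8. Copper-catalysed coupling of this alkyne with 4 under carbonate (CuI, K2CO3, NaI, DMF, rt) would give 6.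

Step 6. A prenyl alkene may be protonated and close onto the neighbouring free phenol (chroman formation) before the last, hindered acetal at O2′ has gone. The fallback would replace the acid-labile acetal by a fluoride-labile one, so that no acid is used at all. It would set out from 1 and 7 and come back at 10. With SEMCl in place of MOMCl, steps 1–5 would give in turn:
- the bis-SEM aldehyde F9,
- the bis-SEM arylacetylene F10,
- its dilithio species F11 (not isolated),
- the bis-prenylated bis-SEM enyne F12,
- the bis-SEM salicylaldehyde F13,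
- the tetra-SEM flavone F14.

TBAF in DMPU at 60 °C would then remove the four SEM groups (attack of fluoride at silicon, loss of ethene and formaldehyde) to give 10.

**Further compounds**

F1 | step 5 | lithium [2,4-bis(methoxymethoxy)-3-(3-methylbut-2-en-1-yl)phenyl]acetylide | [Li]C#Cc1ccc(OCOC)c(CC=C(C)C)c1OCOC
F2 | step 5 | 1-[2-hydroxy-4,6-bis(methoxymethoxy)phenyl]-3-[2,4-bis(methoxymethoxy)-3-(3-methylbut-2-en-1-yl)phenyl]prop-2-yn-1-ol (racemic) | COCOc1cc(O)c(C(O)C#Cc2ccc(OCOC)c(CC=C(C)C)c2OCOC)c(OCOC)c1
F3 | step 5 | 1-[2-hydroxy-4,6-bis(methoxymethoxy)phenyl]-3-[2,4-bis(methoxymethoxy)-3-(3-methylbut-2-en-1-yl)phenyl]prop-2-yn-1-one | COCOc1cc(O)c(C(=O)C#Cc2ccc(OCOC)c(CC=C(C)C)c2OCOC)c(OCOC)c1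
F4 | step 5 | 2-[2,4-bis(methoxymethoxy)-3-(3-methylbut-2-en-1-yl)phenyl]-5,7-bis(methoxymethoxy)-4H-chromen-4-one | CC(C)=CCc1c(OCOC)ccc(-c2cc(=O)c3c(OCOC)cc(OCOC)cc3o2)c1OCOC
F5 | step 5 | chlorozinc derivative at C3 of the tetra-MOM flavone | CC(C)=CCc1c(OCOC)ccc(-c2oc3cc(OCOC)cc(OCOC)c3c(=O)c2[Zn]Cl)c1OCOC
F6 | step 3 | {[2,4-bis(methoxymethoxy)phenyl]ethynyl}tri(propan-2-yl)silane | CC(C)[Si](C#Cc1ccc(OCOC)cc1OCOC)(C(C)C)C(C)C
F7 | step 3 | {[2,4-bis(methoxymethoxy)-3-(3-methylbut-2-en-1-yl)phenyl]ethynyl}tri(propan-2-yl)silane | CC(C)[Si](C#Cc1ccc(OCOC)c(CC=C(C)C)c1OCOC)(C(C)C)C(C)C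
F8 | step 3 | 1-ethynyl-2,4-bis(methoxymethoxy)-3-(3-methylbut-2-en-1-yl)benzene | C#Cc1ccc(OCOC)c(CC=C(C)C)c1OCOC
F9 | step 6 | 2,4-bis{[2-(trimethylsilyl)ethoxy]methoxy}benzaldehyde | C[Si](C)(C)CCOCOc1ccc(C=O)c(OCOCC[Si](C)(C)C)c1
F10 | step 6 | 1-ethynyl-2,4-bis{[2-(trimethylsilyl)ethoxy]methoxy}benzene | C#Cc1ccc(OCOCC[Si](C)(C)C)cc1OCOCC[Si](C)(C)C
F11 | step 6 | lithium (3-lithio-2,4-bis{[2-(trimethylsilyl)ethoxy]methoxy}phenyl)acetylide | [Li]C#Cc1ccc(OCOCC[Si](C)(C)C)c([Li])c1OCOCC[Si](C)(C)C
F12 | step 6 | 3-(3-methylbut-2-en-1-yl)-1-(5-methylhex-4-en-1-yn-1-yl)-2,4-bis{[2-(trimethylsilyl)ethoxy]methoxy}benzene | CC(C)=CCC#Cc1ccc(OCOCC[Si](C)(C)C)c(CC=C(C)C)c1OCOCC[Si](C)(C)C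
F13 | step 6 | 2-hydroxy-4,6-bis{[2-(trimethylsilyl)ethoxy]methoxy}benzaldehyde | C[Si](C)(C)CCOCOc1cc(O)c(C=O)c(OCOCC[Si](C)(C)C)c1
F14 | step 6 | 3-(3-methylbut-2-en-1-yl)-2-[3-(3-methylbut-2-en-1-yl)-2,4-bis{[2-(trimethylsilyl)ethoxy]methoxy}phenyl]-5,7-bis{[2-(trimethylsilyl)ethoxy]methoxy}-4H-chromen-4-one | CC(C)=CCc1c(OCOCC[Si](C)(C)C)ccc(-c2oc3cc(OCOCC[Si](C)(C)C)cc(OCOCC[Si](C)(C)C)c3c(=O)c2CC=C(C)C)c1OCOCC[Si](C)(C)C
A1 | direct plan | 1-[2-hydroxy-4,6-bis(methoxymethoxy)phenyl]-5-methylhex-4-en-1-one | COCOc1cc(O)c(C(=O)CCC=C(C)C)c(OCOC)c1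
A2 | direct plan | 2,4-bis(methoxymethoxy)-3-(3-methylbut-2-en-1-yl)benzoyl chloride | CC(C)=CCc1c(OCOC)ccc(C(=O)Cl)c1OCOC
A3 | direct plan | 1-[2-hydroxy-4,6-bis(methoxymethoxy)phenyl]-3-[2,4-bis(methoxymethoxy)-3-(3-methylbut-2-en-1-yl)phenyl]-2-(3-methylbut-2-en-1-yl)propane-1,3-dione | COCOc1cc(O)c(C(=O)C(CC=C(C)C)C(=O)c2ccc(OCOC)c(CC=C(C)C)c2OCOC)c(OCOC)c1
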